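**Retrosynthetic overview**
- The target is read as (13R)-13-hydroxylabd-8(17)-ene-15,19-dioic acid. The C4 quaternary centre (C18 methyl, C19 acid) comes from a C4 ketone (one-carbon homologation, α-face methylation, oxidation), and the 8(17)-methylene from a C8 ketone.
- Feature: ring B holds the quaternary C10 (bearing C20) between C5 and the chain-bearing C9. With carbonyls at C4 and C8, both neighbours are enolisable and can be corrected, so only C10 needs absolute control.
- Key disconnection: C9–C10 and C5–C6. Ring B is annulated onto preformed ring A (3-methylcyclohex-2-en-1-one) with a (Z)-2-silyloxydiene that carries C11–C16.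
- The diene comes from (R)-mevalonolactone (C13 stereocentre) by ring opening, Wittig extension, regiospecific Mannich methylenation and enol silylation.

Key step: step 9

Remark: labdane numbering is used; the SMILES corresponds to 5α-H, 9α-H, 10β-CH3, 4α-CH3/4β-CO2H and 13R.
Remark: the C13 hydroxyl is carried as a TBS ether because it has to survive aqueous HCl in steps 9 and 12.
Assumption: the enone binds the oxazaborolidinium ion through the C4 carbonyl lone pair syn to C5–H, as 2-cyclohexenone is taken to do. This predicts Si-face addition at C10 for the (S)-catalyst; if the sense proved opposite, the (R)-catalyst would be used with no other change.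

**Route**

Step 1
Reactants: 1 (R)-mevalonolactone
Product: 3 methyl (3R)-3,5-dihydroxy-3-methylpentanoate, via potassium (R)-mevalonate 2 (not isolated)
Conditions: KOH (1.05 equiv), MeOH/H2O, rt; evaporate; MeI, DMF, rt; used at once
Reagents that add atoms: potassium hydroxide, [K+].[OH-]; iodomethane, CI
Why: Lactone saponification followed by SN2 O-methylation of the carboxylate gives the open hydroxy ester without acid, so relactonisation is avoided and C3 is untouched.

Step 2
Reactants: 3 methyl (3R)-3,5-dihydroxy-3-methylpentanoate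
Product: 5 methyl (3R)-3-(tert-butyldimethylsilyloxy)-3-methyl-5-(triethylsilyloxy)pentanoate, via primary triethylsilyl ether 4 (not isolated)
Conditions: TESOTf (1.0 equiv), 2,6-lutidine, CH2Cl2, −78 °C; then TBSOTf (1.3 equiv), −78 → 0 °C
Reagents that add atoms: triethylsilyl trifluoromethanesulfonate, CC[Si](CC)(CC)OS(=O)(=O)C(F)(F)F; tert-butyldimethylsilyl trifluoromethanesulfonate, CC(C)(C)[Si](C)(C)OS(=O)(=O)C(F)(F)F
Why: Sequential chemoselective silylation: the primary hydroxyl reacts with one equivalent of TESOTf at −78 °C, and the tertiary hydroxyl is then covered by TBSOTf on warming.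

Step 3
Reactants: 5 methyl (3R)-3-(tert-butyldimethylsilyloxy)-3-methyl-5-(triethylsilyloxy)pentanoate
Product: 6 methyl (3R)-3-(tert-butyldimethylsilyloxy)-3-methyl-5-oxopentanoate
Conditions: (COCl)2, DMSO, CH2Cl2, −78 → −40 °C; Et3N, → 0 °C
Reagents that add atoms: none
Why: Swern oxidation, in which the chlorosulfonium salt cleaves a primary triethylsilyl ether in the flask and oxidises it directly to the aldehyde while the tertiary TBS ether is inert.

Step 4
Reactants: 6 methyl (3R)-3-(tert-butyldimethylsilyloxy)-3-methyl-5-oxopentanoate; 7 1-(triphenylphosphoranylidene)propan-2-one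
Product: 8 methyl (3R,5E)-3-(tert-butyldimethylsilyloxy)-3-methyl-7-oxooct-5-enoate
Conditions: CH2Cl2, 40 °C
Reagents that add atoms: none
Why: Wittig olefination with a stabilised ylide gives the (E)-enone under neutral conditions, so the β-silyloxy aldehyde does not eliminate.

Step 5
Reactants: 8 methyl (3R,5E)-3-(tert-butyldimethylsilyloxy)-3-methyl-7-oxooct-5-enoate
Product: 10 methyl (3R,5E)-3-(tert-butyldimethylsilyloxy)-9-(dimethylamino)-3-methyl-7-oxonon-5-enoate, via lithium dienolate 9 (not isolated)
Conditions: LiN(iPr)2 (1.05 equiv), THF, −78 °C; N,N-dimethylmethyleneiminium iodide, −78 °C → rt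
Reagents that add atoms: N,N-dimethylmethyleneiminium iodide, C=[N+](C)C.[I-]
Why: Kinetic deprotonation of the enone takes place at the α′-methyl group (cross-conjugated dienolate), so the Mannich aminomethylation installs C6 regiospecifically.

Step 6
Reactants: 10 methyl (3R,5E)-3-(tert-butyldimethylsilyloxy)-9-(dimethylamino)-3-methyl-7-oxonon-5-enoate
Product: 11 methyl (3R)-3-(tert-butyldimethylsilyloxy)-9-(dimethylamino)-3-methyl-7-oxononanoate
Conditions: H2 (1 atm), Pd/C, EtOAc, rt
Reagents that add atoms: none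
Why: Heterogeneous catalytic hydrogenation saturates the conjugated C9=C11 alkene, while ketone, ester, amine and silyl ether are inert in EtOAc.

Step 7
Reactants: 11 methyl (3R)-3-(tert-butyldimethylsilyloxy)-9-(dimethylamino)-3-methyl-7-oxononanoate
Product: 13 methyl (3R)-3-(tert-butyldimethylsilyloxy)-3-methyl-7-oxonon-8-enoate, via trimethylammonium iodide 12 (not isolated)
Conditions: MeI, CH2Cl2, rt; then NaHCO3 (aq), CH2Cl2, rt; used promptly
Reagents that add atoms: none
Why: N-Methylation to the quaternary ammonium salt and E1cB (Hofmann-type) elimination with mild base release the vinyl ketone.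

Step 8
Reactants: 13 methyl (3R)-3-(tert-butyldimethylsilyloxy)-3-methyl-7-oxonon-8-enoate
Product: 14 methyl (3R,6Z)-3,7-bis(tert-butyldimethylsilyloxy)-3-methylnona-6,8-dienoate
Conditions: TBSOTf (1.2 equiv), Et3N, CH2Cl2, −78 → 0 °C; filtration through Et3N-deactivated silica
Reagents that add atoms: tert-butyldimethylsilyl trifluoromethanesulfonate, CC(C)(C)[Si](C)(C)OS(=O)(=O)C(F)(F)F
Why: Soft enolisation of an alkyl vinyl ketone with a silyl triflate and amine base can only go toward C9 and is known to give the (Z)-silyl dienol ether; the ester is far slower to silylate.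

Step 9
Reactants: 14 methyl (3R,6Z)-3,7-bis(tert-butyldimethylsilyloxy)-3-methylnona-6,8-dienoate; 15 3-methylcyclohex-2-en-1-one
Product: 18 methyl (13R)-13-(tert-butyldimethylsilyloxy)-4,8-dioxo-17,18,19-trinorlabdan-15-oate (trans-fused; 5α-H/9α-H/10β-CH3), via cis-fused silyl enol ether cycloadduct 16 (not isolated), via cis-fused dione 17 (not isolated)
Conditions: (S)-3,3-diphenyl-1-(2-methylphenyl)tetrahydro-1H,3H-pyrrolo[1,2-c][1,3,2]oxazaborole (20 mol%), HN(SO2CF3)2 (18 mol%), 15 (3 equiv), CH2Cl2, −78 → −20 °C; then 1 M HCl, THF, 0 °C; then K2CO3 (0.2 equiv), MeOH, rt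
Reagents that add atoms: none
Why: Proposed new method: the N-protonated oxazaborolidine binds the C4 carbonyl of 15 syn to C5–H, the silyl enol ether carbon C9 of 14 attacks the β-carbon C10 on its Si face (the Re face lies against a phenyl group of the catalyst), and ring B is completed through the C5–C6 bond either in the same event ([4+2] closure) or, after silyl transfer to the ring A enolate, by a 6-endo-trig Mukaiyama–Michael closure onto the transient C6=C7–C8=O vinyl ketone. The closest known reactions are Lewis-acid- and triflimide-promoted Diels–Alder or double-Michael annulations of 2-silyloxydienes with 3-methylcyclohex-2-enones (racemic) and oxazaborolidinium-catalysed Diels–Alder reactions of cyclohexenones without a β-substituent; catalyst control over the face of a β,β-disubstituted enone is the new element. C10 is the only centre set by the catalyst, whereas C5 and C9 are formed cis/endo and are then corrected through the C4 and C8 enols, dilute acid unmasking the C8 ketone and K2CO3/MeOH equilibrating toward the trans-fused dione with the C9 chain equatorial. Regiochemistry (C9 to C10, C6 to C5) is secured by the C8 silyloxy group, which makes C9 the nucleophilic diene terminus, and reactivity by the Z enol ether, which keeps the chain outside the s-cis diene. The selectivity needed is facial at C10; the bulky tert-butyldimethylsilyl group and the low temperature are meant to hold back an achiral silyl-triflimide pathway.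

Step 10
Reactants: 18 methyl (13R)-13-(tert-butyldimethylsilyloxy)-4,8-dioxo-17,18,19-trinorlabdan-15-oate
Product: 19 methyl (13R)-13-(tert-butyldimethylsilyloxy)-19-methoxy-8-oxo-17,18-dinorlabd-4(19)-en-15-oate (E/Z mixture)
Conditions: Ph3P(CH2OMe)Cl (1.3 equiv), KN(SiMe3)2 (1.2 equiv), THF, 0 °C; then 18, −78 → 0 °C
Reagents that add atoms: (methoxymethyl)triphenylphosphonium chloride, COC[P+](c1ccccc1)(c1ccccc1)c1ccccc1.[Cl-]
Why: Wittig methoxymethylenation; C4 is flanked only by ring carbons, whereas C8 is screened by the C9 chain with its silyloxy-bearing quaternary carbon, so a limited charge of the bulky ylide should take C4.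

Step 11
Reactants: 19 methyl (13R)-13-(tert-butyldimethylsilyloxy)-19-methoxy-8-oxo-17,18-dinorlabd-4(19)-en-15-oate
Product: 20 methyl (13R)-13-(tert-butyldimethylsilyloxy)-19-methoxy-18-norlabda-4(19),8(17)-dien-15-oate
Conditions: Ph3PCH3Br (3 equiv), KOtBu (2.8 equiv), toluene, rt → 60 °C
Reagents that add atoms: methyltriphenylphosphonium bromide, C[P+](c1ccccc1)(c1ccccc1)c1ccccc1.[Br-]
Why: Wittig methylenation of the remaining hindered ketone with excess ylide; C9 is epimerisable here but already holds its more stable equatorial configuration.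

Step 12
Reactants: 20 methyl (13R)-13-(tert-butyldimethylsilyloxy)-19-methoxy-18-norlabda-4(19),8(17)-dien-15-oate
Product: 21 methyl (13R)-13-(tert-butyldimethylsilyloxy)-19-oxo-18-norlabd-8(17)-en-15-oate (C4 epimers)
Conditions: 1 M HCl (aq), THF, rt
Reagents that add atoms: water, O
Why: Enol ether hydrolysis (C-protonation at C4, hydration of the oxocarbenium ion, loss of methanol) gives the aldehyde; its C4 configuration is irrelevant because step 13 erases it.

Step 13
Reactants: 21 methyl (13R)-13-(tert-butyldimethylsilyloxy)-19-oxo-18-norlabd-8(17)-en-15-oate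
Product: 22 methyl (13R)-13-(tert-butyldimethylsilyloxy)-19-oxolabd-8(17)-en-15-oate (4α-CH3/4β-CHO)
Conditions: KOtBu (1.2 equiv), THF/t-BuOH, 0 °C; MeI (5 equiv), 0 °C → rt
Reagents that add atoms: iodomethane, CI
Why: α-Alkylation of the aldehyde enolate: the exocyclic C4 enolate is methylated on the α face, anti to the axial C20 methyl, so the new methyl is equatorial (C18) and the formyl group axial (C19).

Step 14
Reactants: 22 methyl (13R)-13-(tert-butyldimethylsilyloxy)-19-oxolabd-8(17)-en-15-oate
Product: 23 (13R)-13-(tert-butyldimethylsilyloxy)-15-methoxy-15-oxolabd-8(17)-en-19-oic acid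
Conditions: NaClO2, NaH2PO4, 2-methylbut-2-ene, t-BuOH/H2O, rt
Reagents that add atoms: sodium chlorite, [Na+].[O-]Cl=O
Why: Pinnick oxidation converts the neopentyl aldehyde to the acid without touching the 8(17)-alkene, the added alkene scavenging HOCl.

Step 15
Reactants: 23 (13R)-13-(tert-butyldimethylsilyloxy)-15-methoxy-15-oxolabd-8(17)-en-19-oic acid
Product: 24 (13R)-13-(tert-butyldimethylsilyloxy)labd-8(17)-ene-15,19-dioic acid
Conditions: LiOH, THF/MeOH/H2O, rt → 40 °C; dilute HCl to pH 3
Reagents that add atoms: lithium hydroxide, [Li+].[OH-]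
Why: Saponification of the C15 methyl ester; with the C13 oxygen still silylated no retro-aldol cleavage can occur.

Step 16
Reactants: 24 (13R)-13-(tert-butyldimethylsilyloxy)labd-8(17)-ene-15,19-dioic acid
Product: 25 (13R)-13-hydroxylabd-8(17)-ene-15,19-dioic acid
Conditions: HF·pyridine, THF, 0 °C → rt
Reagents that add atoms: none
Why: Fluoride-mediated cleavage of the tertiary silyl ether under conditions that do not isomerise the exocyclic alkene gives the target.

**Compound list**
1 | (R)-mevalonolactone | O=C1C[C@](C)(O)CCO1 | starting material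
2 | potassium (R)-mevalonate | OCC[C@@](C)(O)CC(=O)[O-].[K+] | intermediate
3 | methyl (3R)-3,5-dihydroxy-3-methylpentanoate | OCC[C@@](C)(O)CC(=O)OC | intermediate
4 | methyl (3R)-3-hydroxy-3-methyl-5-(triethylsilyloxy)pentanoate | CC[Si](CC)(CC)OCC[C@@](C)(O)CC(=O)OC | intermediate
5 | methyl (3R)-3-(tert-butyldimethylsilyloxy)-3-methyl-5-(triethylsilyloxy)pentanoate | CC[Si](CC)(CC)OCC[C@@](C)(O[Si](C)(C)C(C)(C)C)CC(=O)OC | intermediate
6 | methyl (3R)-3-(tert-butyldimethylsilyloxy)-3-methyl-5-oxopentanoate | O=CC[C@@](C)(O[Si](C)(C)C(C)(C)C)CC(=O)OC | intermediate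
7 | 1-(triphenylphosphoranylidene)propan-2-one | CC(=O)C=P(c1ccccc1)(c1ccccc1)c1ccccc1 | starting material
8 | methyl (3R,5E)-3-(tert-butyldimethylsilyloxy)-3-methyl-7-oxooct-5-enoate | CC(=O)/C=C/C[C@@](C)(O[Si](C)(C)C(C)(C)C)CC(=O)OC | intermediate
9 | lithium dienolate of 8 (α′-deprotonated) | [Li]OC(=C)/C=C/C[C@@](C)(O[Si](C)(C)C(C)(C)C)CC(=O)OC | intermediate
10 | methyl (3R,5E)-3-(tert-butyldimethylsilyloxy)-9-(dimethylamino)-3-methyl-7-oxonon-5-enoate | CN(C)CCC(=O)/C=C/C[C@@](C)(O[Si](C)(C)C(C)(C)C)CC(=O)OC | intermediate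
11 | methyl (3R)-3-(tert-butyldimethylsilyloxy)-9-(dimethylamino)-3-methyl-7-oxononanoate | CN(C)CCC(=O)CCC[C@@](C)(O[Si](C)(C)C(C)(C)C)CC(=O)OC | intermediate
12 | trimethylammonium iodide of 11 | C[N+](C)(C)CCC(=O)CCC[C@@](C)(O[Si](C)(C)C(C)(C)C)CC(=O)OC.[I-] | intermediate
13 | methyl (3R)-3-(tert-butyldimethylsilyloxy)-3-methyl-7-oxonon-8-enoate | C=CC(=O)CCC[C@@](C)(O[Si](C)(C)C(C)(C)C)CC(=O)OC | intermediate
14 | methyl (3R,6Z)-3,7-bis(tert-butyldimethylsilyloxy)-3-methylnona-6,8-dienoate | C=C/C(O[Si](C)(C)C(C)(C)C)=C/CC[C@@](C)(O[Si](C)(C)C(C)(C)C)CC(=O)OC | intermediate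
15 | 3-methylcyclohex-2-en-1-one | CC1=CC(=O)CCC1 | starting material
16 | methyl (13R)-8,13-bis(tert-butyldimethylsilyloxy)-4-oxo-17,18,19-trinorlabd-7-en-15-oate (cis-fused; 5β-H, 9β-H, 10β-CH3) | CC(C)(C)[Si](C)(C)OC1=CC[C@H]2[C@](C)(CCCC2=O)[C@@H]1CC[C@@](C)(O[Si](C)(C)C(C)(C)C)CC(=O)OC | intermediate
17 | methyl (13R)-13-(tert-butyldimethylsilyloxy)-4,8-dioxo-17,18,19-trinorlabdan-15-oate (cis-fused; 5β-H, 9β-H) | O=C1CC[C@H]2[C@](C)(CCCC2=O)[C@@H]1CC[C@@](C)(O[Si](C)(C)C(C)(C)C)CC(=O)OC | intermediate
18 | methyl (13R)-13-(tert-butyldimethylsilyloxy)-4,8-dioxo-17,18,19-trinorlabdan-15-oate (trans-fused; 5α-H, 9α-H, 10β-CH3) | O=C1CC[C@@H]2[C@](C)(CCCC2=O)[C@H]1CC[C@@](C)(O[Si](C)(C)C(C)(C)C)CC(=O)OC | intermediate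
19 | methyl (13R)-13-(tert-butyldimethylsilyloxy)-19-methoxy-8-oxo-17,18-dinorlabd-4(19)-en-15-oate | O=C1CC[C@@H]2[C@](C)(CCCC2=COC)[C@H]1CC[C@@](C)(O[Si](C)(C)C(C)(C)C)CC(=O)OC | intermediate
20 | methyl (13R)-13-(tert-butyldimethylsilyloxy)-19-methoxy-18-norlabda-4(19),8(17)-dien-15-oate | C=C1CC[C@@H]2[C@](C)(CCCC2=COC)[C@H]1CC[C@@](C)(O[Si](C)(C)C(C)(C)C)CC(=O)OC | intermediate
21 | methyl (13R)-13-(tert-butyldimethylsilyloxy)-19-oxo-18-norlabd-8(17)-en-15-oate (C4 epimers) | C=C1CC[C@@H]2[C@](C)(CCCC2C=O)[C@H]1CC[C@@](C)(O[Si](C)(C)C(C)(C)C)CC(=O)OC | intermediate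
22 | methyl (13R)-13-(tert-butyldimethylsilyloxy)-19-oxolabd-8(17)-en-15-oate | C=C1CC[C@@H]2[C@](C)(CCC[C@]2(C)C=O)[C@H]1CC[C@@](C)(O[Si](C)(C)C(C)(C)C)CC(=O)OC | intermediate
23 | (13R)-13-(tert-butyldimethylsilyloxy)-15-methoxy-15-oxolabd-8(17)-en-19-oic acid | C=C1CC[C@@H]2[C@](C)(CCC[C@]2(C)C(=O)O)[C@H]1CC[C@@](C)(O[Si](C)(C)C(C)(C)C)CC(=O)OC | intermediate
24 | (13R)-13-(tert-butyldimethylsilyloxy)labd-8(17)-ene-15,19-dioic acid | C=C1CC[C@@H]2[C@](C)(CCC[C@]2(C)C(=O)O)[C@H]1CC[C@@](C)(O[Si](C)(C)C(C)(C)C)CC(=O)O | intermediate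
25 | (13R)-13-hydroxylabd-8(17)-ene-15,19-dioic acid | C=C1CC[C@@H]2[C@](C)(CCC[C@]2(C)C(=O)O)[C@H]1CC[C@@](C)(O)CC(=O)O | target

**Totals**
Total step count: 16. Longest linear sequence: 16 steps (1 → 25); 7 and 15 are purchased.

**Steps most likely to fail**

1. Step 9. The chiral Lewis acid may turn over poorly with the β,β-disubstituted enone. Facial control at C10 may be eroded by an achiral silyl-triflimide pathway, or the diene may be protodesilylated. Equilibration at C5 may also stop short of completion, because the trans preference of an angularly methylated decal-4-one is modest; cis-fused material would be separated and resubmitted to base. Fallback, from 14 and 15: the annulation is run with achiral HN(SO2CF3)2 (10 mol%, CH2Cl2, −78 → −20 °C), which is the known racemic type of this reaction. It should give 16 together with the diastereomeric cycloadduct F1 (opposite configuration at C5, C9 and C10). The same acid and base treatment leads, through the diastereomeric cis-fused dione F2, to 18 and the diastereomeric trans-fused dione F3. These differ in the relation of the decalin to C13 and would be separated by preparative HPLC. The route is rejoined at 18.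

2. Step 10. The ylide may attack C8 or both carbonyls, or may only enolise the ketones, since the steric difference between C4 and C8 is not large. Fallback, from 18: HF·pyridine frees the C13 hydroxyl to give the 13-hydroxy dione F4, which is in equilibrium with its C8 hemiketal. PPTS in MeOH closes it to the cyclic methyl ketal F5 (8-methoxy-8,13-epoxide), which masks C8 alone. Methoxymethylenation of the only remaining ketone gives the ketal enol ether F6. PPTS in wet acetone hydrolyses the ketal, which ionises far faster than the β,β-disubstituted enol ether is protonated, to give the hydroxy ketone enol ether F7. TBSOTf and 2,6-lutidine then return to 19.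

3. Step 13. The aldehyde enolate may be O-methylated, the facial preference may be insufficient, or the base may cause condensation or β-elimination at the side-chain ester. Fallback, from 19: Simmons–Smith cyclopropanation (Et2Zn, CH2I2, CH2Cl2) of the enol ether on the α face gives the spiro methoxycyclopropane F8. Acid ring opening (1 M HCl, THF, 40 °C), with protonation at the cyclopropane CH2, delivers the 4α-methyl-4β-formyl keto aldehyde F9 without any enolate. Pinnick oxidation gives the keto acid F10, and Wittig methylenation with excess Ph3P=CH2 then meets the route at 23.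

**Further compounds**
F1 | step 9 | methyl (13R)-8,13-bis(tert-butyldimethylsilyloxy)-4-oxo-17,18,19-trinorlabd-7-en-15-oate, diastereomer with inverted C5, C9 and C10 | CC(C)(C)[Si](C)(C)OC1=CC[C@@H]2[C@@](C)(CCCC2=O)[C@H]1CC[C@@](C)(O[Si](C)(C)C(C)(C)C)CC(=O)OC
F2 | step 9 | cis-fused dione, diastereomer of 17 with inverted C5, C9 and C10 | O=C1CC[C@@H]2[C@@](C)(CCCC2=O)[C@H]1CC[C@@](C)(O[Si](C)(C)C(C)(C)C)CC(=O)OC
F3 | step 9 | trans-fused dione, diastereomer of 18 with inverted C5, C9 and C10 | O=C1CC[C@H]2[C@@](C)(CCCC2=O)[C@@H]1CC[C@@](C)(O[Si](C)(C)C(C)(C)C)CC(=O)OC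
F4 | step 10 | methyl (13R)-13-hydroxy-4,8-dioxo-17,18,19-trinorlabdan-15-oate (open form of the C8 hemiketal) | O=C1CC[C@@H]2[C@](C)(CCCC2=O)[C@H]1CC[C@@](C)(O)CC(=O)OC
F5 | step 10 | methyl (13R)-8,13-epoxy-8-methoxy-4-oxo-17,18,19-trinorlabdan-15-oate | COC13CC[C@@H]2[C@](C)(CCCC2=O)[C@H]1CC[C@@](C)(O3)CC(=O)OC
F6 | step 10 | methyl (13R)-8,13-epoxy-8,19-dimethoxy-17,18-dinorlabd-4(19)-en-15-oate | COC13CC[C@@H]2[C@](C)(CCCC2=COC)[C@H]1CC[C@@](C)(O3)CC(=O)OC
F7 | step 10 | methyl (13R)-13-hydroxy-19-methoxy-8-oxo-17,18-dinorlabd-4(19)-en-15-oate | O=C1CC[C@@H]2[C@](C)(CCCC2=COC)[C@H]1CC[C@@](C)(O)CC(=O)OC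
F8 | step 13 | spiro methoxycyclopropane at C4 of 19 (CH2 on the α face), C8 ketone retained | O=C1CC[C@@H]2[C@](C)(CCC[C@@]24CC4OC)[C@H]1CC[C@@](C)(O[Si](C)(C)C(C)(C)C)CC(=O)OC
F9 | step 13 | methyl (13R)-13-(tert-butyldimethylsilyloxy)-8,19-dioxo-17-norlabdan-15-oate | O=C1CC[C@@H]2[C@](C)(CCC[C@]2(C)C=O)[C@H]1CC[C@@](C)(O[Si](C)(C)C(C)(C)C)CC(=O)OC
F10 | step 13 | (13R)-13-(tert-butyldimethylsilyloxy)-15-methoxy-8,15-dioxo-17-norlabdan-19-oic acid | O=C1CC[C@@H]2[C@](C)(CCC[C@]2(C)C(=O)O)[C@H]1CC[C@@](C)(O[Si](C)(C)C(C)(C)C)CC(=O)OC
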